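The spiro atom C6, common to ring A (C1–C6) and ring B (C6–C11), owes its chirality solely to the difference between C10 (CHBr) and C8 (CH2). Ring B can therefore be assembled mirror-symmetric around a masked C9 ketone and differentiated later. Everything rests on cutting C6–C7 and C6–C11 together: the α′-enolate of dimedone isobutyl vinylogous ester is alkylated twice by the ethylene ketal of 1,5-diiodopentan-3-one. This single operation closes ring B and creates quaternary C6 beside the C5 gem-dimethyl carbon with no stereochemical demand. A chiral lithium amide then desymmetrises the C9 ketone. Ring A and the C9/C10 halogens follow under substrate control.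

Key step: step 4

Remark on locants: C1 (C=CH2), C2, C3 (CHOH), C4 (CHBr), C5 (CMe2), C6 (spiro), C7, C8, C9 (CClMe), C10 (CHBr), C11; all names use these spiro[5.5]undecane locants, and the "C1 face" and "C5 face" of ring B are the faces on which those atoms lie.
Remark on step 6: the (R,R)-amide is assigned by analogy with 4-tert-butylcyclohexanone; if a first correlation shows the opposite sense, the (S,S)-amine is used and nothing else changes.
Remark on ring B: all facial arguments assume the chair or half-chair in which quaternary C5 is equatorial and sp2 C1 is axial on ring B.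

Step 1
Reactants: 1 dimedone; 2 isobutanol
Product: 3 3-isobutoxy-5,5-dimethylcyclohex-2-en-1-one
Conditions: p-TsOH·H2O (cat.), toluene, reflux, Dean–Stark
Reagents that add atoms: none
Why: Acid-catalysed condensation of the enolised 1,3-dione with the alcohol (vinylogous esterification) is driven by azeotropic removal of water, and the symmetry of 1 allows only one vinylogous ester.

Step 2
Reactants: 4 1,5-dichloropentan-3-one; 5 ethylene glycol
Product: 6 2,2-bis(2-chloroethyl)-1,3-dioxolane
Conditions: p-TsOH·H2O (cat.), toluene, reflux, Dean–Stark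
Reagents that add atoms: none
Why: Standard acid-catalysed ketalisation masks the ketone, and acidic rather than basic conditions avoid loss of HCl from the β-chloro ketone.

Step 3
Reactants: 6 2,2-bis(2-chloroethyl)-1,3-dioxolane
Product: 7 2,2-bis(2-iodoethyl)-1,3-dioxolane
Conditions: NaI (4 equiv), acetone, reflux
Reagents that add atoms: sodium iodide, [Na+].[I-]
Why: Finkelstein exchange at two unhindered primary carbons is driven by precipitation of NaCl and gives the more reactive bis-electrophile without touching the ketal.

Step 4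
Reactants: 3 3-isobutoxy-5,5-dimethylcyclohex-2-en-1-one; 7 2,2-bis(2-iodoethyl)-1,3-dioxolane
Product: 9 3-isobutoxy-5,5-dimethylspiro[5.5]undec-2-ene-1,9-dione 9-(ethylene ketal), via monoalkylated iodide 8 (not isolated)
Conditions: LiN(i-Pr)2 (1.05 equiv), THF, −78 °C; cannulate into 7 (1.15 equiv), DMPU, −78 → 0 °C; LiN(i-Pr)2 (1.3 equiv), −78 → 23 °C
Reagents that add atoms: none
Why: LiN(i-Pr)2 removes a C6–H (the α′ position, kinetically preferred over the vinylogous C4–H) and the lithium enolate displaces iodide from one arm of 7 by SN2 to give 8 (C6–C7), after which a second equivalent of base regenerates the now fully substituted C1–C6 enolate, which attacks the remaining iodoethyl arm (C6–C11). The closest known reaction type is spiroannulation of 3-alkoxycyclohex-2-enones by double α′-alkylation with α,ω-dihalides, that is a Stork–Danheiser alkylation run twice. Ring B closes in the 6-exo-tet mode. No stereocentre arises, because ring B of 9 has a mirror plane through C6 and C9, so C6 carries two identical arms. The step needs α′ over γ regiochemistry, C- over O-alkylation and cyclisation over E2 or bridging of two enolates: the first is secured by irreversible deprotonation at −78 °C, the second by the tight lithium enolate and by the eight-membered ring that O-closure would require, the third by inverse addition to a slight excess of 7, the soft primary iodide and DMPU. The hindered bond beside quaternary C5 is deliberately left to the intramolecular event.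

Step 5
Reactants: 9 3-isobutoxy-5,5-dimethylspiro[5.5]undec-2-ene-1,9-dione 9-(ethylene ketal)
Product: 10 3-isobutoxy-5,5-dimethylspiro[5.5]undec-2-ene-1,9-dione
Conditions: PPTS (0.2 equiv), acetone–H2O (10:1), 50 °C
Reagents that add atoms: water, O
Why: Mild acid-catalysed ketal hydrolysis cleaves the dialkyl ketal much faster than the conjugated and far less basic vinylogous ester, so ring A stays masked while the C9 ketone is released.

Step 6
Reactants: 10 3-isobutoxy-5,5-dimethylspiro[5.5]undec-2-ene-1,9-dione
Product: 12 (6R)-3-isobutoxy-5,5-dimethyl-1-oxospiro[5.5]undeca-2,9-dien-9-yl trifluoromethanesulfonate, via lithium enolate 11 (not isolated)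
Conditions: (R,R)-bis(1-phenylethyl)amine, n-BuLi, LiCl, THF, −78 °C; 10; then N-(5-chloropyridin-2-yl)bis(trifluoromethanesulfonimide), −78 → 0 °C
Reagents that add atoms: N-(5-chloropyridin-2-yl)bis(trifluoromethanesulfonimide), O=S(=O)(N(c1ccc(Cl)cn1)S(=O)(=O)C(F)(F)F)C(F)(F)F
Why: Enantioselective deprotonation of a prochiral 4,4-disubstituted cyclohexanone by a C2-symmetric chiral lithium amide followed by O-sulfonylation, in which ring B is locked as the chair with C5 equatorial, the amide selects one of the two enantiotopic axial α-hydrogens (C10–H over C8–H), and this choice alone makes C6 stereogenic (6R) and fixes the enol triflate at C9=C10.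

Step 7
Reactants: 12 (6R)-3-isobutoxy-5,5-dimethyl-1-oxospiro[5.5]undeca-2,9-dien-9-yl trifluoromethanesulfonate
Product: 13 (6R)-3-isobutoxy-5,5,9-trimethylspiro[5.5]undeca-2,9-dien-1-one
Conditions: MeZnCl (1.5 equiv), Pd(PPh3)4 (5 mol %), THF, 23 → 45 °C
Reagents that add atoms: methylzinc chloride, C[Zn]Cl
Why: Negishi coupling of the alkenyl triflate under zerovalent palladium catalysis replaces C–OTf by C–CH3 without moving the alkene, and the mild organozinc leaves the vinylogous ester alone, so C6 is untouched.

Step 8
Reactants: 14 (tributylstannyl)methanol; 15 ethyl vinyl ether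
Product: 16 tributyl[(1-ethoxyethoxy)methyl]stannane
Conditions: PPTS (cat.), CH2Cl2, 0 → 23 °C
Reagents that add atoms: none
Why: Acid-catalysed addition of the alcohol to the vinyl ether gives the mixed acetal and turns the tin compound into a protected hydroxymethyl anion equivalent.

Step 9
Reactants: 13 (6R)-3-isobutoxy-5,5,9-trimethylspiro[5.5]undeca-2,9-dien-1-one; 16 tributyl[(1-ethoxyethoxy)methyl]stannane
Product: 18 (6R)-1-(hydroxymethyl)-5,5,9-trimethylspiro[5.5]undeca-1,9-dien-3-one, via tertiary carbinol adduct 17 (not isolated)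
Conditions: 16, n-BuLi, THF, −78 °C; CeCl3; 13, −78 → 0 °C; then 0.5 M aq HCl, THF, 0 → 23 °C
Reagents that add atoms: water, O
Why: Tin–lithium exchange gives the α-alkoxymethyllithium, whose CeCl3-assisted 1,2-addition to the hindered C1 carbonyl and acid-induced Stork–Danheiser transposition move the carbonyl to C3 and place the future methylidene carbon on C1, while the same dilute acid removes the acetal yet is too weak to protonate C9=C10 and erode C6.

Step 10
Reactants: 18 (6R)-1-(hydroxymethyl)-5,5,9-trimethylspiro[5.5]undeca-1,9-dien-3-one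
Product: 21 (4S,6S)-4-bromo-1-(hydroxymethyl)-5,5,9-trimethylspiro[5.5]undeca-1,9-dien-3-one, via bis-silyl dienol ether 19 (not isolated), via silyl-protected bromo enone 20 (not isolated)
Conditions: LiN(i-Pr)2 (2.3 equiv), THF, −78 °C; TMSCl (2.6 equiv); NBS (1.0 equiv), −78 °C; citric acid, MeOH, 0 °C; Et3N (cat.), CH2Cl2, 23 °C
Reagents that add atoms: N-bromosuccinimide, O=C1CCC(=O)N1Br
Why: Kinetic α′-deprotonation of the enone at C4, silylation and bromination of the 2-silyloxydiene with NBS (far more nucleophilic than C9=C10) give the α′-bromo enone, and amine-mediated enolisation should funnel C4 to the equatorial (4S) bromide of the ring A conformer that tucks the C1 substituent under sp2 C10 rather than under the axial C8–H.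

Step 11
Reactants: 21 (4S,6S)-4-bromo-1-(hydroxymethyl)-5,5,9-trimethylspiro[5.5]undeca-1,9-dien-3-one
Product: 22 (3R,4S,6S)-4-bromo-1-(hydroxymethyl)-5,5,9-trimethylspiro[5.5]undeca-1,9-dien-3-ol
Conditions: i-Bu2AlH (3.5 equiv), CH2Cl2, −78 °C; aq potassium sodium tartrate
Reagents that add atoms: none
Why: In this 1,2-reduction of the enone the axial C5 methyl blocks the face of C3=O on which the bromine lies, so hydride should enter from the opposite face and give the axial (3R) alcohol cis to the equatorial C4 bromine, a relationship that also precludes epoxide closure.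

Step 12
Reactants: 22 (3R,4S,6S)-4-bromo-1-(hydroxymethyl)-5,5,9-trimethylspiro[5.5]undeca-1,9-dien-3-ol
Product: 25 (3R,4S,6S)-4-bromo-5,5,9-trimethyl-1-methylidenespiro[5.5]undec-9-en-3-ol, via sulfonyl hydrazone adduct 23 (not isolated), via allylic diazene 24 (not isolated)
Conditions: N′-isopropylidene-2-nitrobenzenesulfonohydrazide (IPNBSH), PPh3, DEAD, THF, 0 → 23 °C; then CF3CH2OH–H2O (1:1), 23 °C
Reagents that add atoms: none
Why: Mitsunobu displacement of the unhindered primary allylic alcohol, hydrazone hydrolysis, loss of sulfinate and retro-ene loss of N2 from the allylic diazene (reductive allylic transposition) deliver hydrogen to C2 and move the alkene to exocyclic C1=CH2 under neutral conditions that spare C3 and C4, the hindered axial C3–OH being too slow to compete.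

Step 13
Reactants: 25 (3R,4S,6S)-4-bromo-5,5,9-trimethyl-1-methylidenespiro[5.5]undec-9-en-3-ol
Product: 26 (3R,4S,6S)-4-bromo-5,5,9-trimethyl-1-methylidene-3-(triethylsilyloxy)spiro[5.5]undec-9-ene
Conditions: Et3SiOTf, 2,6-lutidine, CH2Cl2, −78 → 0 °C
Reagents that add atoms: triethylsilyl trifluoromethanesulfonate, CC[Si](CC)(CC)OS(=O)(=O)C(F)(F)F
Why: Silylation with the triflate overcomes the hindrance of the axial C3–OH, removes the only other hydroxyl before the C9 alcohol must be activated, and should loosen the ring A chair that parks the methylidene under C10.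

Step 14
Reactants: 26 (3R,4S,6S)-4-bromo-5,5,9-trimethyl-1-methylidene-3-(triethylsilyloxy)spiro[5.5]undec-9-ene
Product: 27 (3R,4S,6S,9R,10S)-4-bromo-9,10-epoxy-5,5,9-trimethyl-1-methylidene-3-(triethylsilyloxy)spiro[5.5]undecane
Conditions: mCPBA (1.05 equiv), NaHCO3, CH2Cl2, −20 → 0 °C
Reagents that add atoms: 3-chloroperoxybenzoic acid, O=C(OO)c1cccc(Cl)c1
Why: Prilezhaev epoxidation picks the electron-rich trisubstituted C9=C10 over the hindered 1,1-disubstituted C1=CH2, and with C1 axial on the ring B half-chair the peracid should attack the C5 face, as in epoxidation of rigid cyclohexenes anti to an axial homoallylic substituent.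

Step 15
Reactants: 27 (3R,4S,6S,9R,10S)-4-bromo-9,10-epoxy-5,5,9-trimethyl-1-methylidene-3-(triethylsilyloxy)spiro[5.5]undecane
Product: 28 (3R,4S,6S,9R,10R)-4,10-dibromo-5,5,9-trimethyl-1-methylidene-3-(triethylsilyloxy)spiro[5.5]undecan-9-ol
Conditions: LiBr (5 equiv), AcOH (3 equiv), THF, 23 → 40 °C
Reagents that add atoms: lithium bromide, [Li+].[Br-]
Why: Weakly acidic bromide opening of the epoxide is SN2-like at the less substituted C10 and follows the trans-diaxial (Fürst–Plattner) path of the half-chair with C5 equatorial, so inversion places bromine on the C1 face (10R) while the C9–O bond and its configuration are kept.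

Step 16
Reactants: 28 (3R,4S,6S,9R,10R)-4,10-dibromo-5,5,9-trimethyl-1-methylidene-3-(triethylsilyloxy)spiro[5.5]undecan-9-ol
Product: 30 (3R,4S,6S,9R,10R)-4,10-dibromo-9-chloro-5,5,9-trimethyl-1-methylidenespiro[5.5]undecan-3-ol, via silyl-protected bromochloride 29 (not isolated)
Conditions: 1-chloro-N,N,2-trimethylprop-1-en-1-amine (1.5 equiv), CH2Cl2, 0 → 23 °C; then HF·pyridine, pyridine, THF, 0 °C
Reagents that add atoms: 1-chloro-N,N,2-trimethylprop-1-en-1-amine, CC(C)=C(Cl)N(C)C
Why: In this neutral deoxychlorination with an α-chloroenamine the antiperiplanar C10 bromine assists ionisation of the activated tertiary C9–O bond and chloride opens the resulting bromonium ion at the tertiary carbon from the C5 face, giving net retention (9R) and the trans Br/Cl array, after which buffered fluoride frees the C3–OH.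

Compound list
1 | dimedone | CC1(C)CC(=O)CC(=O)C1 | starting material
2 | isobutanol | CC(C)CO | starting material
3 | 3-isobutoxy-5,5-dimethylcyclohex-2-en-1-one | CC(C)COC1=CC(=O)CC(C)(C)C1 | intermediate
4 | 1,5-dichloropentan-3-one | O=C(CCCl)CCCl | starting material
5 | ethylene glycol | OCCO | starting material
6 | 2,2-bis(2-chloroethyl)-1,3-dioxolane | ClCCC1(CCCl)OCCO1 | intermediate
7 | 2,2-bis(2-iodoethyl)-1,3-dioxolane | ICCC1(CCI)OCCO1 | intermediate
8 | 6-{2-[2-(2-iodoethyl)-1,3-dioxolan-2-yl]ethyl}-3-isobutoxy-5,5-dimethylcyclohex-2-en-1-one (racemic, not isolated) | O=C1C=C(OCC(C)C)CC(C)(C)C1CCC1(CCI)OCCO1 | intermediate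
9 | 3-isobutoxy-5,5-dimethylspiro[5.5]undec-2-ene-1,9-dione 9-(ethylene ketal) (achiral) | O=C1C=C(OCC(C)C)CC(C)(C)C12CCC3(CC2)OCCO3 | intermediate
10 | 3-isobutoxy-5,5-dimethylspiro[5.5]undec-2-ene-1,9-dione (achiral) | O=C1C=C(OCC(C)C)CC(C)(C)C12CCC(=O)CC2 | intermediate
11 | lithium (6R)-C9=C10 enolate of 10 (not isolated) | O=C1C=C(OCC(C)C)CC(C)(C)[C@]12CCC([O-])=CC2.[Li+] | intermediate
12 | (6R)-3-isobutoxy-5,5-dimethyl-1-oxospiro[5.5]undeca-2,9-dien-9-yl trifluoromethanesulfonate | O=C1C=C(OCC(C)C)CC(C)(C)[C@]12CCC(OS(=O)(=O)C(F)(F)F)=CC2 | intermediate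
13 | (6R)-3-isobutoxy-5,5,9-trimethylspiro[5.5]undeca-2,9-dien-1-one | O=C1C=C(OCC(C)C)CC(C)(C)[C@]12CCC(C)=CC2 | intermediate
14 | (tributylstannyl)methanol | OC[Sn](CCCC)(CCCC)CCCC | starting material
15 | ethyl vinyl ether | C=COCC | starting material
16 | tributyl[(1-ethoxyethoxy)methyl]stannane (racemic acetal) | CCOC(C)OC[Sn](CCCC)(CCCC)CCCC | intermediate
17 | (6R)-1-[(1-ethoxyethoxy)methyl]-3-isobutoxy-5,5,9-trimethylspiro[5.5]undeca-2,9-dien-1-ol (epimers at C1 and the acetal carbon, not isolated) | CCOC(C)OCC1(O)C=C(OCC(C)C)CC(C)(C)[C@]12CCC(C)=CC2 | intermediate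
18 | (6R)-1-(hydroxymethyl)-5,5,9-trimethylspiro[5.5]undeca-1,9-dien-3-one | OCC1=CC(=O)CC(C)(C)[C@]12CCC(C)=CC2 | intermediate
19 | (6R)-5,5,9-trimethyl-3-(trimethylsilyloxy)-1-[(trimethylsilyloxy)methyl]spiro[5.5]undeca-1,3,9-triene (not isolated) | C[Si](C)(C)OCC1=CC(O[Si](C)(C)C)=CC(C)(C)[C@]12CCC(C)=CC2 | intermediate
20 | (6S)-4-bromo-5,5,9-trimethyl-1-[(trimethylsilyloxy)methyl]spiro[5.5]undeca-1,9-dien-3-one (C4 epimers, not isolated) | C[Si](C)(C)OCC1=CC(=O)C(Br)C(C)(C)[C@]12CCC(C)=CC2 | intermediate
21 | (4S,6S)-4-bromo-1-(hydroxymethyl)-5,5,9-trimethylspiro[5.5]undeca-1,9-dien-3-one | OCC1=CC(=O)[C@@H](Br)C(C)(C)[C@]12CCC(C)=CC2 | intermediate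
22 | (3R,4S,6S)-4-bromo-1-(hydroxymethyl)-5,5,9-trimethylspiro[5.5]undeca-1,9-dien-3-ol | OCC1=C[C@@H](O)[C@@H](Br)C(C)(C)[C@]12CCC(C)=CC2 | intermediate
23 | N-alkylated N′-isopropylidene-2-nitrobenzenesulfonohydrazide derived from the primary alcohol of 22 (not isolated) | CC(C)=NN(CC1=C[C@@H](O)[C@@H](Br)C(C)(C)[C@]12CCC(C)=CC2)S(=O)(=O)c1ccccc1[N+](=O)[O-] | intermediate
24 | allylic diazene (C1–CH2–N=NH) derived from 23 (not isolated) | N=NCC1=C[C@@H](O)[C@@H](Br)C(C)(C)[C@]12CCC(C)=CC2 | intermediate
25 | (3R,4S,6S)-4-bromo-5,5,9-trimethyl-1-methylidenespiro[5.5]undec-9-en-3-ol | C=C1C[C@@H](O)[C@@H](Br)C(C)(C)[C@]12CCC(C)=CC2 | intermediate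
26 | (3R,4S,6S)-4-bromo-5,5,9-trimethyl-1-methylidene-3-(triethylsilyloxy)spiro[5.5]undec-9-ene | C=C1C[C@@H](O[Si](CC)(CC)CC)[C@@H](Br)C(C)(C)[C@]12CCC(C)=CC2 | intermediate
27 | (3R,4S,6S,9R,10S)-4-bromo-9,10-epoxy-5,5,9-trimethyl-1-methylidene-3-(triethylsilyloxy)spiro[5.5]undecane (oxygen on the C5 face) | C=C1C[C@@H](O[Si](CC)(CC)CC)[C@@H](Br)C(C)(C)[C@]12CC[C@@]3(C)O[C@H]3C2 | intermediate
28 | (3R,4S,6S,9R,10R)-4,10-dibromo-5,5,9-trimethyl-1-methylidene-3-(triethylsilyloxy)spiro[5.5]undecan-9-ol | C=C1C[C@@H](O[Si](CC)(CC)CC)[C@@H](Br)C(C)(C)[C@]12CC[C@@](C)(O)[C@H](Br)C2 | intermediate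
29 | (3R,4S,6S,9R,10R)-4,10-dibromo-9-chloro-5,5,9-trimethyl-1-methylidene-3-(triethylsilyloxy)spiro[5.5]undecane (not isolated) | C=C1C[C@@H](O[Si](CC)(CC)CC)[C@@H](Br)C(C)(C)[C@]12CC[C@@](C)(Cl)[C@H](Br)C2 | intermediate
30 | (3R,4S,6S,9R,10R)-4,10-dibromo-9-chloro-5,5,9-trimethyl-1-methylidenespiro[5.5]undecan-3-ol | C=C1C[C@@H](O)[C@@H](Br)C(C)(C)[C@]12CC[C@@](C)(Cl)[C@H](Br)C2 | target

Total step count: 16
Longest linear sequence: 14 steps (steps 2–7 and 9–16, from 1,5-dichloropentan-3-one)

Steps most likely to fail

Step 4. The second alkylation builds a quaternary carbon next to another one. Slow ring closure would let E2 loss of HI from the iodoethyl arm, deprotonation at C4 or bridging of two enolates by one dihalide take over. The fallback sets out from 3 and builds ring B by cycloaddition.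
- A Mannich reaction of the lithium enolate with dimethyl(methylidene)ammonium iodide should give the 6-(dimethylaminomethyl) ketone F1.
- MeI converts it into the trimethylammonium iodide F2.
- Aqueous NaHCO3 eliminates this to the 6-methylidene vinylogous ester F3.
- A thermal Diels–Alder reaction with 2-(trimethylsilyloxy)buta-1,3-diene (toluene, 120 °C) should give the spiro silyl enol ether F4 with the para orientation, placing the oxygen on C9.
- Dilute acid hydrolysis returns to the route at 10.

Step 15. The bromide trajectory at C10 runs past axial C1 and the methylidene group. The opening may therefore be sluggish, may be diverted to attack at C9, or may give way to rearrangement of the epoxide to a ketone. The fallback sets out from 26 and adds both halogens in one anti addition across C9=C10 (NBS, ClTi(Oi-Pr)3, CH2Cl2–hexane, −20 °C). Only a bromonium ion on the C1 face can be opened at tertiary C9 through a chair-like trans-diaxial transition state. The required diastereomer is separated by chromatography and the route is rejoined at 29. This is held in reserve because that face is the more hindered one. It makes no new compound (F0).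

Step 10. Facial selectivity at C4 depends only on a remote difference between C7 and C11. The bromination may therefore be poorly selective, the amine equilibration may stay incomplete, and the base may isomerise the γ-hydroxy enone. The fallback sets out from 21 used as its C4 epimer mixture and replaces substrate control by reagent control. Asymmetric transfer hydrogenation under dynamic kinetic resolution is used (RuCl(p-cymene)[TsDPEN] as whichever antipode gives the (3R) alcohol, HCO2H–Et3N, 23–40 °C), known for cyclic α-halo ketones to give cis-halohydrins. It should reduce only the matched, continuously epimerising bromide and rejoin the route at 22. It makes no new compound (F0).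

Further compounds
F1 | step 4 | 6-[(dimethylamino)methyl]-3-isobutoxy-5,5-dimethylcyclohex-2-en-1-one (racemic) | CN(C)CC1C(=O)C=C(OCC(C)C)CC1(C)C
F2 | step 4 | [(4-isobutoxy-6,6-dimethyl-2-oxocyclohex-3-en-1-yl)methyl]trimethylammonium iodide (racemic) | C[N+](C)(C)CC1C(=O)C=C(OCC(C)C)CC1(C)C.[I-]
F3 | step 4 | 3-isobutoxy-5,5-dimethyl-6-methylidenecyclohex-2-en-1-one | C=C1C(=O)C=C(OCC(C)C)CC1(C)C
F4 | step 4 | 3-isobutoxy-5,5-dimethyl-9-(trimethylsilyloxy)spiro[5.5]undeca-2,9-dien-1-one (racemic) | O=C1C=C(OCC(C)C)CC(C)(C)C12CCC(O[Si](C)(C)C)=CC2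
F0 | step 15 | none | none
F0 | step 10 | none | none
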